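## The problem

Target **26** is an ent-halimane. Rings A (C1–C5, C10) and B (C5–C10) share the C5–C10 bond, and because C10 belongs to the C1/C10 olefin only C5 of the ring fusion is stereogenic. Four ring stereocentres must be set in a fixed relation: quaternary C4 (methyl C19 axial, carboxyl C18 equatorial), C5, C8 (methyl C17) and quaternary C9 (methyl C20 cis to C17, plus the chain C11–C15). These four sit around one bicycle and can control one another in a single ring-forming event. The chain stereocentres C13 (tertiary alcohol) and C14 (acetate) are insulated from C9 by the methylenes C11 and C12 and can only be set by a reagent. The fragile parts are the C14 acetate beside a free primary C15 hydroxyl (hydrolysis and 1,2-acyl shift under base), the tertiary C13 carbinol, and the trisubstituted C1/C10 olefin, which strong acid can move to the tetrasubstituted C5/C10 position with loss of C5. The C18 carboxyl hangs on a quaternary carbon, so it cannot be freed from a simple ester once the acetate is present and is better made late by oxidation. The feature that opens a short route is the pattern "H on C8, C20 on C9, unsaturation at C10": this is what a labdane C8 cation gives after H9 moves to C8, C20 moves from C10 to C9 and C1 loses a proton. Rings A and B with all four ring stereocentres can therefore come from an acyclic (E,E)-diene carrying an epoxide at C3–C4, with C3 holding the absolute information and C4 already bearing the C18 oxygen.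

## Retrosynthesis

**26 to 21 (oxygen functions only).** The C14 acetate, the C18 carboxyl and the free C15 hydroxyl are traced back to diol **21**, in which O15 is a p-methoxybenzyl ether and C18 a silyl ether. In **21** only the secondary C14 hydroxyl can be acylated (C13 is tertiary, O15 is blocked), so the acetate goes on without selectivity problems to give **22**. The carboxyl is then made by oxidation of the freed C18 alcohol (**23**, then **25** through aldehyde **24**), which avoids any ester hydrolysis next to the acetate. The last step, oxidative removal of the benzyl ether, is the only one in which the acetate has a free primary hydroxyl beside it, and it runs near neutrality.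

**21 to 18 (C13–O and C14–O).** The 13S,14R pattern is the anti-dihydroxylation product of the (E)-C13/C14 olefin; a syn dihydroxylation would need the Z olefin, which is hard to make from a methyl ketone. The diol is therefore cut to epoxide **20**, its free alcohol **19**, and allylic alcohol **18**. Forward, a Sharpless epoxidation must set C13 and C14 by reagent control, and water must then open the tertiary carbon C13 with inversion.

**18 to 13 (C13=C14 and C12–C13).** The olefin is cut to methyl ketone **16** and a two-carbon phosphonate (ester **17** in between). The C12–C13 bond is cut to sulfone **13** and an acetyl donor (β-keto sulfone **15**). The sulfone serves twice: it is the carbanion handle at C12, and before that the inert chain terminus during the cationic step. The neighbouring cut C11–C12 would need a nucleophile or electrophile on a carbon next to quaternary C9 and is worse.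

**13 to 11 (C3–H to C3–OH).** A hydroxyl is added back at C3 because an epoxide initiator leaves one there. Forward this costs a two-step radical deoxygenation through thionocarbonate **12**, which is acceptable because the C3 oxygen also carries the absolute configuration and provides the counter-ion that steers the end of the cascade.

**11 to 7 (C4–C5, C9–C10 and C9–C20 formed; C10–C20 broken).** Both rings and the four ring stereocentres are cut in one stroke to the acyclic (3R,4R)-epoxy diene **7**. The neighbouring option, stopping at a labdane and rearranging it later, needs two steps and a strong Brønsted acid that would equilibrate the olefin. The single cascade under a proton-scavenging Lewis acid is shorter and keeps the kinetic olefin. The forward reaction must fold chair–chair, must not lose a proton at the labdane stage, and must end by loss of H1 and not H5.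

**7 to 1 and 2.** The silyl ether and the epoxide are removed to allylic alcohol **5** (through epoxy alcohol **6**), the C18 oxygen to sulfone **4**, and the C11–C12 bond to farnesyl bromide **2** and methyl phenyl sulfone **1**. Forward these are an alkylation, an allylic oxidation that must pick the terminal (E)-methyl group, a Sharpless epoxidation and a silylation.

## Roads not taken

**Alternative 1:** Ring A is cut at C2–C3 and C4–C5 as an intramolecular Diels–Alder reaction. A ring B diene (C2, C1, C10, C5) carries at O6 the mixed ester of methyl methylenemalonate (**A1**); heating should give tricyclic lactone **A2**, with the C19 carbonyl tied to O6.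
- Merits: the olefin ends at C1/C10 by construction, and the tether should fix C4 relative to C5 in the same event. On olefin position this road is better than the chosen one.
- Weak points: ester-tethered cycloadditions through a three-atom tether are reluctant, because the ester prefers the conformation that holds the dienophile away from the diene. Methylenemalonates polymerise easily. The diene terminus C5 is fully substituted within the ring. Ring B with quaternary C9, C8 and a correctly placed C6 oxygen has to be made first. After the cycloaddition the C19 lactone carbon must be reduced to a methyl group and the C6 oxygen removed, at least five redox steps that build nothing.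
- Comparison: the chosen plan sets against the better olefin control a precursor (**7**) made in four steps, both rings and four stereocentres in one operation, and a counter-ion argument for the proton loss, backed by a two-stage fallback.

**Alternative 2:** Ring B is cut at C9–C10 as a redox-relay Heck cyclisation. The C10 alkenyl triflate of a finished ring A (**A3**) would add 6-exo across the (E)-C9/C11 olefin, after which palladium walks from C11 to the C13 carbinol and leaves as the ketone **A4**.
- Merits: the olefin position is fixed by the triflate carbon. C9 has no β-hydrogen, so the relay can only run toward C13. The C13 ketone appears in the same step, so no sulfone chemistry is needed. **A4** matches ketone **16** of the chosen route with C18 already at the ester level.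
- Weak points: insertion into a trisubstituted olefin to make quaternary C9 is slow. The face of that insertion, which sets C9 against C8 and C5, is governed only by a flexible tether conformation. **A3** needs ring A with C4 and C5, an acyclic C8 stereocentre and a defined trisubstituted olefin, a long linear preparation. The hindered C18 methyl ester would have to be exchanged before the acetate goes on, which takes back the steps saved.
- Comparison: better on olefin position and on the ketone; worse on length before the key step and on control of C9, which in the chosen plan follows from a stereospecific 1,2-shift.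

**Alternative 3:** Ring A is cut at C4–C5 as an anodic olefin coupling. Oxidation of the ketene dithioacetal at C4/C18 in **A5** gives a radical cation that C5 of the allylsilane attacks; silicon leaves C1 and methanol caps C18, giving **A6**.
- Merits: the silyl group fixes the C1/C10 olefin without doubt. C18 arrives at the acid oxidation level, so no late oxidation of a neopentyl alcohol is needed. The conditions are mild. On both points this road is better than the chosen one.
- Weak points: two adjacent stereocentres, quaternary C4 and C5, form with nothing but a remote quaternary C9 (methyl against chain) to choose the face, and the methyl/dithiane differentiation at C4 is small. **A5** needs ring B with C8 and C9 set and an allylsilane of defined position, again a long preparation. The dithiane orthoester has to be unmasked with thiophilic or oxidising reagents.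
- Comparison: the chosen plan sets against this the stereospecific origin of C4 and C5 (epoxide inversion and chair fold) and its short precursor, at the price of a less certain proton loss.

Key step: step 5

Remark on the chemistry: atoms carry halimane numbers throughout and faces refer to the usual drawing (ring A left, C10 at the top, β toward the viewer). The tartrate sense of both Sharpless epoxidations is assigned from the rule that (E)-allylic alcohols give (2S,3S)-epoxides with L-(+)-diethyl tartrate and (2R,3R)-epoxides with the D-(−)-ester.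

## Route

Step 1
Reactants: 1 methyl phenyl sulfone; 2 (2E,6E)-farnesyl bromide
Product: 4 [(3E,7E)-4,8,12-trimethyltrideca-3,7,11-trien-1-yl]sulfonylbenzene (homofarnesyl phenyl sulfone), via (phenylsulfonyl)methyllithium 3 (not isolated)
Conditions: 1 (2.5 equiv), n-BuLi, THF, −78 °C; then 2, −78 to 0 °C
Reagents that add atoms: none
Why: SN2 alkylation of an α-sulfonyl carbanion by a primary allylic bromide; the excess of lithiated sulfone suppresses double alkylation and attack at the CH2Br carbon leaves both olefin geometries untouched.

Step 2
Reactants: 4 homofarnesyl phenyl sulfone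
Product: 5 (2E,6E,10E)-2,6,10-trimethyl-13-(phenylsulfonyl)trideca-2,6,10-trien-1-ol
Conditions: SeO2 (cat.), t-BuOOH, salicylic acid (cat.), CH2Cl2, rt
Reagents that add atoms: tert-butyl hydroperoxide, CC(C)(C)OO
Why: SeO2 allylic oxidation (ene reaction, then [2,3]-shift) goes for the (E)-methyl group of the terminal, most electron-rich trisubstituted olefin and gives the (E)-allylic alcohol; the sulfone is inert.

Step 3
Reactants: 5 terminal (E)-allylic alcohol
Product: 6 [(2R,3R)-3-[(3E,7E)-3,7-dimethyl-10-(phenylsulfonyl)deca-3,7-dien-1-yl]-2-methyloxiran-2-yl]methanol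
Conditions: Ti(OiPr)4 (cat.), D-(−)-diethyl tartrate (cat.), t-BuOOH, 4 Å molecular sieves, CH2Cl2, −20 °C
Reagents that add atoms: tert-butyl hydroperoxide, CC(C)(C)OO
Why: Sharpless asymmetric epoxidation; only the olefin of the allylic alcohol is delivered oxygen, and with the D-(−)-tartrate an (E)-2-methyl-2-alken-1-ol gives the (2R,3R)-epoxide, which fixes C4 and C3 of the later skeleton.

Step 4
Reactants: 6 (2R,3R)-epoxy alcohol
Product: 7 tert-butyl{[(2R,3R)-3-[(3E,7E)-3,7-dimethyl-10-(phenylsulfonyl)deca-3,7-dien-1-yl]-2-methyloxiran-2-yl]methoxy}diphenylsilane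
Conditions: TBDPSCl, imidazole, DMF, rt
Reagents that add atoms: tert-butyl(chloro)diphenylsilane, CC(C)(C)[Si](Cl)(c1ccccc1)c1ccccc1
Why: Silylation of the only hydroxyl; the bulky, weakly basic silyl ether neither chelates the Lewis acid nor takes part in the epoxide opening of the next step.

Step 5
Reactants: 7 (3R,4R)-epoxy diene silyl ether (halimane numbering)
Product: 11 (3R,4S,5S,8R,9S)-18-(tert-butyldiphenylsilyloxy)-12-(phenylsulfonyl)-13,14,15,16-tetranor-ent-halim-1(10)-en-3-ol, via ent-labdan-8-yl cation 8 (not isolated), via C9 cation 9 (not isolated), via ent-halim-10-yl cation 10 (not isolated)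
Conditions: MeAlCl2 (2.5 equiv), CH2Cl2 (high dilution), −78 °C; then Et3N, MeOH, aqueous work-up
Reagents that add atoms: none
Why: Proposed new method: MeAlCl2 binds the epoxide oxygen, C5 of the C5/C10 olefin opens C4 with inversion (6-endo closure of ring A) and C9 of the C8/C9 olefin bonds to C10 (6-endo-trig closure of ring B) through a chair–chair fold, giving cation 8 as a zwitterion with the aluminate R–O–AlMeCl2 at O3; the closest known reactions are MeAlCl2 epoxy-polyene bicyclisations that end at this stage by proton loss and Brønsted-acid backbone rearrangements of labdane olefins. Cation 8 has no base or π-nucleophile within reach, since the chain past C11 carries only the sulfone and the one basic site sits on ring A, so the axial H9 should shift to C8 (cation 9) and the axial C20 methyl from C10 to C9 (cation 10), each shift bringing the charge closer to the counter-ion and relieving the 1,3-diaxial C19/C20 contact. C4 is set by inversion at the (4R)-epoxide carbon, C5 by anti addition across the (E)-olefin in the chair fold that the C3 oxygen (equatorial) dictates, C8 by the suprafacial hydride shift on the β face and C9 by the suprafacial methyl shift on the α face, anti to the departing hydride. The step needs cation 10 to lose H1 and not H5: the aluminate (its oxygen or its Al–CH3 bond) lies on the α face beside C1 and C2, H5 lies on the β face behind the C18 silyl ether, and the oxygens at C3 and C18 disfavour charge build-up at C5. The proton leaves as methane, so the termination is irreversible and the 1(10)-olefin cannot equilibrate to the 5(10)-isomer.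

Step 6
Reactants: 11 3-hydroxy halimene sulfone
Product: 12 O-phenyl thionocarbonate of 11 at O3, (3R,4S,5S,8R,9S)
Conditions: PhOC(S)Cl, pyridine, DMAP (cat.), CH2Cl2, rt
Reagents that add atoms: O-phenyl chlorothionoformate, S=C(Cl)Oc1ccccc1
Why: DMAP-catalysed acylation of the equatorial C3 hydroxyl prepares the Barton–McCombie deoxygenation; no base strong enough to touch the sulfone α-protons is used.

Step 7
Reactants: 12 thionocarbonate
Product: 13 (4S,5S,8R,9S)-18-(tert-butyldiphenylsilyloxy)-12-(phenylsulfonyl)-13,14,15,16-tetranor-ent-halim-1(10)-ene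
Conditions: Bu3SnH, AIBN (cat.), toluene, 100 °C
Reagents that add atoms: none
Why: Barton–McCombie deoxygenation: the stannyl radical adds to C=S, the C3–O bond fragments and the secondary C3 radical takes hydrogen from Bu3SnH. At high Bu3SnH concentration this homoallylic radical is reduced before it can add to the C1/C10 olefin, as in the deoxygenation of steroidal 5-en-3-ols.

Step 8
Reactants: 13 deoxygenated sulfone
Product: 15 (4S,5S,8R,9S)-18-(tert-butyldiphenylsilyloxy)-12-(phenylsulfonyl)-14,15-dinor-ent-halim-1(10)-en-13-one (both C12 epimers), via C12-lithio sulfone 14 (not isolated)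
Conditions: n-BuLi (1.1 equiv), THF, −78 °C; MeC(O)N(OMe)Me, −78 to 0 °C; aq. NH4Cl
Reagents that add atoms: N-methoxy-N-methylacetamide, CC(=O)N(C)OC
Why: α-Lithiation of the alkyl phenyl sulfone and C-acylation by a Weinreb amide; the chelated tetrahedral adduct survives until work-up, so one equivalent of base suffices and no second addition occurs.

Step 9
Reactants: 15 β-keto sulfone
Product: 16 (4S,5S,8R,9S)-18-(tert-butyldiphenylsilyloxy)-14,15-dinor-ent-halim-1(10)-en-13-one
Conditions: SmI2, THF/MeOH, −78 °C
Reagents that add atoms: none
Why: Reductive desulfonylation of a β-keto sulfone by electron transfer from SmI2; the C–S bond α to the carbonyl breaks to the enolate, which MeOH protonates, and the isolated olefin and silyl ether are not reduced.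

Step 10
Reactants: 16 methyl ketone
Product: 17 ethyl (4S,5S,8R,9S,13E)-18-(tert-butyldiphenylsilyloxy)-ent-halima-1(10),13-dien-15-oate
Conditions: (EtO)2P(O)CH2CO2Et, NaH, THF, 0 to 60 °C; chromatography
Reagents that add atoms: triethyl phosphonoacetate, CCOC(=O)CP(=O)(OCC)OCC
Why: Horner–Wadsworth–Emmons olefination of a methyl ketone; the (E)-enoate should predominate because the larger C12 chain ends up trans to the ester, and the minor (Z)-isomer is removed by chromatography.

Step 11
Reactants: 17 (E)-enoate
Product: 18 (4S,5S,8R,9S,13E)-18-(tert-butyldiphenylsilyloxy)-ent-halima-1(10),13-dien-15-ol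
Conditions: i-Bu2AlH, CH2Cl2, −78 °C
Reagents that add atoms: none
Why: 1,2-Reduction of the α,β-unsaturated ester by i-Bu2AlH gives the allylic alcohol; the silyl ether and the C1/C10 olefin do not react.

Step 12
Reactants: 18 (E)-allylic alcohol
Product: 19 (4S,5S,8R,9S,13R,14R)-13,14-epoxy-18-(tert-butyldiphenylsilyloxy)-ent-halim-1(10)-en-15-ol
Conditions: Ti(OiPr)4 (cat.), D-(−)-diethyl tartrate (cat.), t-BuOOH, 4 Å molecular sieves, CH2Cl2, −20 °C
Reagents that add atoms: tert-butyl hydroperoxide, CC(C)(C)OO
Why: Sharpless asymmetric epoxidation of a geraniol-type (E)-3-methyl-2-alken-1-ol; the D-(−)-tartrate gives the (2R,3R)-epoxy alcohol, here 13R,14R, by reagent control because the ring stereocentres are too remote to interfere, and the C1/C10 olefin has no directing hydroxyl.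

Step 13
Reactants: 19 epoxy alcohol
Product: 20 15-O-(4-methoxybenzyl) ether of 19, (4S,5S,8R,9S,13R,14R)
Conditions: NaH, PMBCl, Bu4NI (cat.), THF/DMF, 0 °C to rt
Reagents that add atoms: 4-methoxybenzyl chloride, COc1ccc(CCl)cc1
Why: Williamson etherification of the only hydroxyl; in an aprotic medium the alkoxide is benzylated faster than it undergoes Payne rearrangement.

Step 14
Reactants: 20 epoxy ether
Product: 21 (4S,5S,8R,9S,13S,14R)-15-(4-methoxybenzyloxy)-18-(tert-butyldiphenylsilyloxy)-ent-halim-1(10)-ene-13,14-diol
Conditions: HClO4 (cat.), THF/H2O, 0 °C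
Reagents that add atoms: water, O
Why: Acid-catalysed hydrolysis of a trisubstituted epoxide: water attacks the tertiary carbon C13 from the rear, which inverts C13 (R to S) and leaves C14 (R) untouched, giving the anti-diol. Dilute acid at 0 °C should be too weak to protonate the C1/C10 olefin or to cleave either ether.

Step 15
Reactants: 21 13,14-diol
Product: 22 14-acetate of 21, (4S,5S,8R,9S,13S,14R)-14-acetoxy-15-(4-methoxybenzyloxy)-18-(tert-butyldiphenylsilyloxy)-ent-halim-1(10)-en-13-ol
Conditions: Ac2O, pyridine, DMAP (cat.), CH2Cl2, 0 °C
Reagents that add atoms: acetic anhydride, CC(=O)OC(C)=O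
Why: DMAP-catalysed acetylation takes the secondary C14 hydroxyl and leaves the tertiary C13 hydroxyl on steric grounds.

Step 16
Reactants: 22 acetate silyl ether
Product: 23 (4S,5S,8R,9S,13S,14R)-14-acetoxy-15-(4-methoxybenzyloxy)-ent-halim-1(10)-ene-13,18-diol
Conditions: Bu4NF, AcOH, THF, rt
Reagents that add atoms: none
Why: Fluoride cleavage of the silyl ether; the AcOH buffer keeps the medium non-basic so the acetate is not cleaved, and its only free neighbour, the tertiary C13 hydroxyl, is a poor acceptor for acyl migration.

Step 17
Reactants: 23 C18 alcohol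
Product: 25 (4S,5S,8R,9S,13S,14R)-14-acetoxy-13-hydroxy-15-(4-methoxybenzyloxy)-ent-halim-1(10)-en-18-oic acid, via C18 aldehyde 24 (not isolated)
Conditions: 2-azaadamantane N-oxyl (cat.), NaOCl (cat.), NaClO2, MeCN/aq. NaH2PO4–Na2HPO4 (pH 6.7), rt to 35 °C
Reagents that add atoms: sodium chlorite, [Na+].[O-]Cl=O
Why: Nitroxyl-catalysed oxidation of the primary alcohol to the aldehyde and chlorite oxidation of that aldehyde (Pinnick type) in one flask; the unhindered nitroxyl reaches the neopentyl alcohol, and the tertiary alcohol, acetate, benzyl ether and olefin are not oxidised under these buffered conditions.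

Step 18
Reactants: 25 acid with O15 benzyl ether
Product: 26 (4S,5S,8R,9S,13S,14R)-14-acetoxy-13,15-dihydroxy-ent-halim-1(10)-en-18-oic acid (CNP0164901.1)
Conditions: DDQ, CH2Cl2/aq. NaH2PO4–Na2HPO4 (pH 7), 0 °C
Reagents that add atoms: none
Why: Oxidative cleavage of the p-methoxybenzyl ether by DDQ (hydride abstraction, then hydrolysis of the oxocarbenium ion) under buffered, near-neutral conditions that should neither hydrolyse nor shift the C14 acetate.

## Compound list

1 | methyl phenyl sulfone | CS(=O)(=O)c1ccccc1 | starting material
2 | (2E,6E)-farnesyl bromide | CC(C)=CCC/C(C)=C/CC/C(C)=C/CBr | starting material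
3 | (phenylsulfonyl)methyllithium | [Li]CS(=O)(=O)c1ccccc1 | intermediate
4 | [(3E,7E)-4,8,12-trimethyltrideca-3,7,11-trien-1-yl]sulfonylbenzene | CC(C)=CCC/C(C)=C/CC/C(C)=C/CCS(=O)(=O)c1ccccc1 | intermediate
5 | (2E,6E,10E)-2,6,10-trimethyl-13-(phenylsulfonyl)trideca-2,6,10-trien-1-ol | OC/C(C)=C/CC/C(C)=C/CC/C(C)=C/CCS(=O)(=O)c1ccccc1 | intermediate
6 | [(2R,3R)-3-[(3E,7E)-3,7-dimethyl-10-(phenylsulfonyl)deca-3,7-dien-1-yl]-2-methyloxiran-2-yl]methanol | O=S(=O)(c1ccccc1)CC/C=C(\C)CC/C=C(\C)CC[C@H]2O[C@]2(C)CO | intermediate
7 | tert-butyldiphenylsilyl ether of 6; (3R,4R)-epoxide in halimane numbering | O=S(=O)(c1ccccc1)CC/C=C(\C)CC/C=C(\C)CC[C@H]2O[C@]2(C)CO[Si](c3ccccc3)(c4ccccc4)C(C)(C)C | intermediate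
8 | ent-labdan-8-yl cation, zwitterion with the O3 aluminate (H5 β, H9 β, C20 α on C10) | O=S(=O)(c1ccccc1)CC[C@H]2[C@]3(C)CC[C@@H](O[Al-](C)(Cl)Cl)[C@](C)(CO[Si](c4ccccc4)(c5ccccc5)C(C)(C)C)[C@H]3CC[C+]2C | intermediate
9 | C9 cation after the hydride shift, zwitterion (H8 β, C17 α, C20 α on C10) | O=S(=O)(c1ccccc1)CC[C+]2[C@]3(C)CC[C@@H](O[Al-](C)(Cl)Cl)[C@](C)(CO[Si](c4ccccc4)(c5ccccc5)C(C)(C)C)[C@H]3CC[C@H]2C | intermediate
10 | ent-halim-10-yl cation after the methyl shift, zwitterion (C20 α on C9) | O=S(=O)(c1ccccc1)CC[C@]2(C)[C+]3CC[C@@H](O[Al-](C)(Cl)Cl)[C@](C)(CO[Si](c4ccccc4)(c5ccccc5)C(C)(C)C)[C@H]3CC[C@H]2C | intermediate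
11 | (3R,4S,5S,8R,9S)-18-(tert-butyldiphenylsilyloxy)-12-(phenylsulfonyl)-13,14,15,16-tetranor-ent-halim-1(10)-en-3-ol | O=S(=O)(c1ccccc1)CC[C@]2(C)C3=CC[C@@H](O)[C@](C)(CO[Si](c4ccccc4)(c5ccccc5)C(C)(C)C)[C@H]3CC[C@H]2C | intermediate
12 | O-phenyl thionocarbonate of 11 at O3 | O=S(=O)(c1ccccc1)CC[C@]2(C)C3=CC[C@@H](OC(=S)Oc6ccccc6)[C@](C)(CO[Si](c4ccccc4)(c5ccccc5)C(C)(C)C)[C@H]3CC[C@H]2C | intermediate
13 | (4S,5S,8R,9S)-18-(tert-butyldiphenylsilyloxy)-12-(phenylsulfonyl)-13,14,15,16-tetranor-ent-halim-1(10)-ene | O=S(=O)(c1ccccc1)CC[C@]2(C)C3=CCC[C@](C)(CO[Si](c4ccccc4)(c5ccccc5)C(C)(C)C)[C@H]3CC[C@H]2C | intermediate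
14 | C12-lithio derivative of 13 | [Li]C(C[C@]1(C)C2=CCC[C@](C)(CO[Si](c3ccccc3)(c4ccccc4)C(C)(C)C)[C@H]2CC[C@H]1C)S(=O)(=O)c5ccccc5 | intermediate
15 | (4S,5S,8R,9S)-18-(tert-butyldiphenylsilyloxy)-12-(phenylsulfonyl)-14,15-dinor-ent-halim-1(10)-en-13-one, both C12 epimers | CC(=O)C(C[C@]2(C)C3=CCC[C@](C)(CO[Si](c4ccccc4)(c5ccccc5)C(C)(C)C)[C@H]3CC[C@H]2C)S(=O)(=O)c1ccccc1 | intermediate
16 | (4S,5S,8R,9S)-18-(tert-butyldiphenylsilyloxy)-14,15-dinor-ent-halim-1(10)-en-13-one | CC(=O)CC[C@]1(C)C2=CCC[C@](C)(CO[Si](c3ccccc3)(c4ccccc4)C(C)(C)C)[C@H]2CC[C@H]1C | intermediate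
17 | ethyl (4S,5S,8R,9S,13E)-18-(tert-butyldiphenylsilyloxy)-ent-halima-1(10),13-dien-15-oate | CCOC(=O)/C=C(\C)CC[C@]1(C)C2=CCC[C@](C)(CO[Si](c3ccccc3)(c4ccccc4)C(C)(C)C)[C@H]2CC[C@H]1C | intermediate
18 | (4S,5S,8R,9S,13E)-18-(tert-butyldiphenylsilyloxy)-ent-halima-1(10),13-dien-15-ol | OC/C=C(\C)CC[C@]1(C)C2=CCC[C@](C)(CO[Si](c3ccccc3)(c4ccccc4)C(C)(C)C)[C@H]2CC[C@H]1C | intermediate
19 | (4S,5S,8R,9S,13R,14R)-13,14-epoxy-18-(tert-butyldiphenylsilyloxy)-ent-halim-1(10)-en-15-ol | OC[C@H]1O[C@]1(C)CC[C@]2(C)C3=CCC[C@](C)(CO[Si](c4ccccc4)(c5ccccc5)C(C)(C)C)[C@H]3CC[C@H]2C | intermediate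
20 | 15-O-(4-methoxybenzyl) ether of 19 | COc1ccc(COC[C@H]2O[C@]2(C)CC[C@]3(C)C4=CCC[C@](C)(CO[Si](c5ccccc5)(c6ccccc6)C(C)(C)C)[C@H]4CC[C@H]3C)cc1 | intermediate
21 | (4S,5S,8R,9S,13S,14R)-15-(4-methoxybenzyloxy)-18-(tert-butyldiphenylsilyloxy)-ent-halim-1(10)-ene-13,14-diol | O[C@H](COCc1ccc(OC)cc1)[C@@](C)(O)CC[C@]2(C)C3=CCC[C@](C)(CO[Si](c4ccccc4)(c5ccccc5)C(C)(C)C)[C@H]3CC[C@H]2C | intermediate
22 | 14-acetate of 21 | CC(=O)O[C@H](COCc1ccc(OC)cc1)[C@@](C)(O)CC[C@]2(C)C3=CCC[C@](C)(CO[Si](c4ccccc4)(c5ccccc5)C(C)(C)C)[C@H]3CC[C@H]2C | intermediate
23 | (4S,5S,8R,9S,13S,14R)-14-acetoxy-15-(4-methoxybenzyloxy)-ent-halim-1(10)-ene-13,18-diol | CC(=O)O[C@H](COCc1ccc(OC)cc1)[C@@](C)(O)CC[C@]2(C)C3=CCC[C@](C)(CO)[C@H]3CC[C@H]2C | intermediate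
24 | (4S,5S,8R,9S,13S,14R)-14-acetoxy-13-hydroxy-15-(4-methoxybenzyloxy)-ent-halim-1(10)-en-18-al | CC(=O)O[C@H](COCc1ccc(OC)cc1)[C@@](C)(O)CC[C@]2(C)C3=CCC[C@](C)(C=O)[C@H]3CC[C@H]2C | intermediate
25 | (4S,5S,8R,9S,13S,14R)-14-acetoxy-13-hydroxy-15-(4-methoxybenzyloxy)-ent-halim-1(10)-en-18-oic acid | CC(=O)O[C@H](COCc1ccc(OC)cc1)[C@@](C)(O)CC[C@]2(C)C3=CCC[C@](C)(C(=O)O)[C@H]3CC[C@H]2C | intermediate
26 | (4S,5S,8R,9S,13S,14R)-14-acetoxy-13,15-dihydroxy-ent-halim-1(10)-en-18-oic acid (CNP0164901.1) | CC(=O)O[C@H](CO)[C@@](C)(O)CC[C@]1(C)C2=CCC[C@](C)(C(=O)O)[C@H]2CC[C@H]1C | target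

## Step count and least certain steps

Total: 18 steps. Longest linear sequence: 18 steps, from 1 and 2 to 26.

**Step 5 (key step).** Three processes could spoil it. The first is proton loss from the C8 cation before the hydride and methyl shifts, which ends the cascade at the labdane stage. The second is loss of H5 in place of H1 from the C10 cation, or capture of that cation by the C3 oxygen on the α face. The third is a slow start, because the C18 oxygen withdraws charge from C4 and the epoxide may rearrange to a carbonyl compound. The fallback uses two known reaction types in two flasks and sets out from 7. A Lewis-acid bicyclisation of 7 is run so that it ends by proton loss at the labdane stage and gives 3-hydroxy-18-silyloxy-12-phenylsulfonyl-tetranor-ent-labd-8(17)-ene F1 together with its endocyclic olefin isomers. F1 is then treated with a strong Brønsted acid in a non-nucleophilic solvent at low temperature, which regenerates the C8 cation and lets the backbone rearrangement known for labdane olefins run. The 1(10)-olefin is separated from the 5(10)-isomer and the route is rejoined at 11.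

**Step 14.** The tertiary C13–O bond may ionise fully before water arrives, which erodes the inversion at C13. Water may also attack C14, or the acid may start to move the C1/C10 olefin. The fallback builds the same diol by two SN2 events and sets out from 18. Sharpless epoxidation with L-(+)-diethyl tartrate gives the (13S,14S)-epoxy alcohol F2. Payne rearrangement and hydroxide opening of the terminal epoxide (NaOH, t-BuOH/H2O) invert C14 and give the (13S,14R)-13,14,15-triol F3. The dibutylstannylene acetal (Bu2SnO) with PMBCl and CsF etherifies the primary hydroxyl, and the route is rejoined at 21.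

**Step 10.** The olefination may give too little preference for the (E)-enoate, and any (Z)-isomer carried on would end as the wrong C13/C14 diastereomer. The fallback fixes the geometry by a syn carbometalation and sets out from 16. The kinetic enol phosphate (LiN(i-Pr)2, ClP(O)(OEt)2) is eliminated with more LiN(i-Pr)2 to the terminal alkyne F4. Negishi carboalumination (Me3Al, Cp2ZrCl2 cat.) followed by paraformaldehyde gives the (E)-allylic alcohol directly, and the route is rejoined at 18.

**Step 18.** Once O15 is free, the acetate may migrate from O14 to O15 on contact with buffer, silica or traces of base, and DDQ may attack other positions of the polyfunctional acid. The fallback creates the acetate in the very last operation and sets out from 21. DDQ gives the triol F3. Trimethyl orthoacetate with pyridinium p-toluenesulfonate gives the 14,15-cyclic orthoacetate F5. Bu4NF frees the C18 alcohol F6. Dess–Martin periodinane and then NaClO2 give the acid F7. Dilute aqueous acetic acid opens the orthoester, by kinetic collapse of the hemiorthoester, to the secondary acetate and the primary alcohol, which is 26.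

## Further compounds

F1 | step 5 | (3R)-3-hydroxy-18-(tert-butyldiphenylsilyloxy)-12-(phenylsulfonyl)-13,14,15,16-tetranor-ent-labd-8(17)-ene (H5 β, H9 β, C20 α) | O=S(=O)(c1ccccc1)CC[C@H]2[C@]3(C)CC[C@@H](O)[C@](C)(CO[Si](c4ccccc4)(c5ccccc5)C(C)(C)C)[C@H]3CCC2=C
F2 | step 14 | (4S,5S,8R,9S,13S,14S)-13,14-epoxy-18-(tert-butyldiphenylsilyloxy)-ent-halim-1(10)-en-15-ol | OC[C@@H]1O[C@@]1(C)CC[C@]2(C)C3=CCC[C@](C)(CO[Si](c4ccccc4)(c5ccccc5)C(C)(C)C)[C@H]3CC[C@H]2C
F3 | step 14 | (4S,5S,8R,9S,13S,14R)-18-(tert-butyldiphenylsilyloxy)-ent-halim-1(10)-ene-13,14,15-triol | O[C@H](CO)[C@@](C)(O)CC[C@]1(C)C2=CCC[C@](C)(CO[Si](c3ccccc3)(c4ccccc4)C(C)(C)C)[C@H]2CC[C@H]1C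
F4 | step 10 | (4S,5S,8R,9S)-18-(tert-butyldiphenylsilyloxy)-15,16-dinor-ent-halim-1(10)-en-13-yne (terminal alkyne from the methyl ketone) | C#CCC[C@]1(C)C2=CCC[C@](C)(CO[Si](c3ccccc3)(c4ccccc4)C(C)(C)C)[C@H]2CC[C@H]1C
F5 | step 18 | 14,15-O-(1-methoxyethylidene) orthoacetate of F3 (13-OH free, orthoester carbon as a mixture) | COC1(C)OC[C@@H](O1)[C@@](C)(O)CC[C@]2(C)C3=CCC[C@](C)(CO[Si](c4ccccc4)(c5ccccc5)C(C)(C)C)[C@H]3CC[C@H]2C
F6 | step 18 | 14,15-orthoacetate with free C18 alcohol | COC1(C)OC[C@@H](O1)[C@@](C)(O)CC[C@]2(C)C3=CCC[C@](C)(CO)[C@H]3CC[C@H]2C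
F7 | step 18 | 14,15-orthoacetate of the 13,14,15-trihydroxy-ent-halim-1(10)-en-18-oic acid | COC1(C)OC[C@@H](O1)[C@@](C)(O)CC[C@]2(C)C3=CCC[C@](C)(C(=O)O)[C@H]3CC[C@H]2C
A1 | alternative 1 | ring B diene with the methyl methylenemalonate ester at O6 and the C13 dioxolane | CC1(OCCO1)CC[C@]2(C)C(C=C)=C[C@@H](OC(=O)C(=C)C(=O)OC)C[C@H]2C
A2 | alternative 1 | tricyclic C19/O6 lactone with C18 methyl ester and C13 dioxolane | CC5(OCCO5)CC[C@]1(C)C2=CCC[C@]3(C(=O)OC)[C@H]2[C@@H](OC3=O)C[C@H]1C
A3 | alternative 2 | ring A C10 alkenyl triflate with the (E)-C9/C11 olefin and the C13 carbinol (C13 either configuration) | CC(O)C/C=C(\C)[C@H](C)CC[C@H]1C(OS(=O)(=O)C(F)(F)F)=CCC[C@]1(C)C(=O)OC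
A4 | alternative 2 | ent-halim-1(10)-ene core with C13 methyl ketone and C18 methyl ester | CC(=O)CC[C@]1(C)C2=CCC[C@](C)(C(=O)OC)[C@H]2CC[C@H]1C
A5 | alternative 3 | ring B allylsilane with the C4/C18 ketene dithioacetal and the C13 dioxolane (C1 either configuration) | CC1(OCCO1)CC[C@]2(C)C(C([Si](C)(C)C)CCC(C)=C3SCCCS3)=CCC[C@H]2C
A6 | alternative 3 | bicyclic core with C18 as 2-methoxy-1,3-dithiane and the C13 dioxolane | CC3(OCCO3)CC[C@]1(C)C2=CCC[C@](C)(C4(OC)SCCCS4)[C@H]2CC[C@H]1C
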